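**Strategy**

The target is cut at its symmetry element, the C3–C3' bond, and at N1–C2 and N1'–C2' of the two pyrrole rings. Because both halves are identical 6-bromoindol-3-yl units carrying a replaceable group at C2, two molecules of one ortho-alkynylaniline can be cyclised and joined on palladium in a single oxidative operation that closes both pyrrole rings and makes the biaryl bond. The monomer is 5-bromo-2-[(triethylsilyl)ethynyl]aniline, made in one Sonogashira step. Its silicon ends up on C2 and C2', where N-bromosuccinimide exchanges it for bromine. The aryl bromides at C6 and C6' are carried through from the start.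

Key step: step 2

Assumption: compounds 1 and 2 are bought; the aniline nitrogen stays unprotected throughout, since the free NH2 is the nucleophile of the key step and the target has free N–H groups. C5 of the aniline becomes C6 of the indole, and the target is achiral.

**Route**

Step 1
Reactants: 1 5-bromo-2-iodoaniline; 2 (triethylsilyl)acetylene
Product: 3 5-bromo-2-[(triethylsilyl)ethynyl]aniline
Conditions: PdCl2(PPh3)2 (2 mol%), CuI (4 mol%), Et3N, THF, rt, argon
Reagents that add atoms: none
Why: Sonogashira coupling, in which zerovalent palladium inserts into the C–I bond far faster than into the C–Br bond at room temperature, so only the iodide should be replaced while the free aniline and the silyl cap are tolerated by the mild amine medium.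

Step 2
Reactants: 3 5-bromo-2-[(triethylsilyl)ethynyl]aniline (two molecules)
Product: 4 6,6'-dibromo-2,2'-bis(triethylsilyl)-1H,1'H-3,3'-biindole
Conditions: Pd(OAc)2 (10 mol%), Cu(OAc)2 (20 mol%), NaOAc (2 equiv), O2 (1 atm), 4 Å MS, DMSO (0.5 M), 50 °C
Reagents that add atoms: none
Why: Pd(OAc)2 binds the alkyne of 3, the aniline nitrogen adds anti to the metal at the silicon-bearing carbon and acetate takes up the proton, giving a 2-silylindol-3-ylpalladium acetate; this species activates the alkyne of a second molecule of 3 for the same aminopalladation (or two such species exchange ligands), the resulting bis(indol-3-yl)palladium reductively eliminates the C3–C3' bond, and Cu(OAc)2 with O2 returns zerovalent palladium to the divalent state. The closest known reaction type is the oxidative cyclisation–homocoupling of 2-alkynylanilines to 2,2'-disubstituted 3,3'-biindoles under divalent palladium, here applied to a silyl-capped alkyne. Each pyrrole ring closes in the 5-endo-dig mode, the only one the ortho arrangement of NH2 and alkyne allows, so N1–C2 and N1'–C2' form with silicon on C2 and C2' and palladium on C3 and C3'. No stereocentre arises, and any hindered rotation about the new biaryl axis is irrelevant because the target is achiral. The step needs homocoupling to outrun protonolysis of the C3–Pd bond, which the dry, acetate-buffered aprotic medium, the high substrate concentration and the fairly high palladium loading should favour. The aryl bromides should survive because phosphine-free zerovalent palladium is reoxidised faster than it inserts into C–Br at 50 °C, and the triethylsilyl cap, sturdier than a trimethylsilyl one, should resist acetate and copper long enough to be carried onto C2.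

Step 3
Reactants: 4 6,6'-dibromo-2,2'-bis(triethylsilyl)-1H,1'H-3,3'-biindole
Product: 6 2,2',6,6'-tetrabromo-1H,1'H-3,3'-biindole, via 2-bromo-2'-silyl biindole 5 (not isolated)
Conditions: NBS (2.05 equiv), CH2Cl2, −20 °C to 0 °C, dark
Reagents that add atoms: N-bromosuccinimide, O=C1CCC(=O)N1Br
Why: Electrophilic ipso-substitution of a heteroarylsilane (bromodesilylation), in which bromonium attack on the electron-rich C2=C3 bond of each pyrrole ring gives a cation that loses the triethylsilyl group at C2 more easily than any proton, so bromine should enter only where silicon sat and leave the benzenoid C–H positions, deactivated by the C6 bromine, untouched at low temperature.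

**Compound list**

1 | 5-bromo-2-iodoaniline | Nc1cc(Br)ccc1I | starting material
2 | (triethylsilyl)acetylene | CC[Si](CC)(CC)C#C | starting material
3 | 5-bromo-2-[(triethylsilyl)ethynyl]aniline | CC[Si](CC)(CC)C#Cc1ccc(Br)cc1N | intermediate
4 | 6,6'-dibromo-2,2'-bis(triethylsilyl)-1H,1'H-3,3'-biindole | CC[Si](CC)(CC)c1[nH]c2cc(Br)ccc2c1-c1c([Si](CC)(CC)CC)[nH]c2cc(Br)ccc12 | intermediate
5 | 2,6,6'-tribromo-2'-(triethylsilyl)-1H,1'H-3,3'-biindole (formed and consumed in step 3) | CC[Si](CC)(CC)c1[nH]c2cc(Br)ccc2c1-c1c(Br)[nH]c2cc(Br)ccc12 | intermediate
6 | 2,2',6,6'-tetrabromo-1H,1'H-3,3'-biindole | Brc1ccc2c(-c3c(Br)[nH]c4cc(Br)ccc34)c(Br)[nH]c2c1 | target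

**Count**

Total steps: 3. Longest linear sequence: 3 steps (1 → 3 → 4 → 6).

**Steps most likely to fail**

1. Step 2. Protonolysis of the C3–Pd bond of the first-formed indolylpalladium acetate may outrun delivery of the second indole unit, all the more as the two triethylsilyl groups crowd the diorganopalladium, so the cycle would close at the monomer stage. Acetate may also cleave the alkynyl C–Si bond before cyclisation. The fallback gives up the silicon handle and builds the C3–C3' bond by carbonyl chemistry; it sets out from 3 and comes back at 6. Heating 3 with TBAF in THF should remove the silyl cap and close the ring to 6-bromo-1H-indole F1, which can also be bought. Base-catalysed addition of F1 through C3 to the ketone of commercial 6-bromoisatin (Et2NH cat., EtOH, rt) should give racemic 6-bromo-3-(6-bromo-1H-indol-3-yl)-3-hydroxyindolin-2-one F2. Reduction with BH3·THF, with loss of both oxygen atoms and aromatisation, should give 6,6'-dibromo-1H,1'H-3,3'-biindole F3. Bromination of the two free C2–H positions of F3 with NBS (2.0 equiv, THF, −78 °C to 0 °C) should then give 6.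

2. Step 3. Electrophilic bromine may not stay confined to the two silicon-bearing carbons: oxidation of the electron-rich N–H biindole or substitution on the benzenoid rings may compete, or the exchange may stall after the first silicon because of the twisted, hindered biaryl. The fallback replaces electrophilic substitution by directed metalation; it sets out from 4 and comes back at 6. Protodesilylation of 4 with TFA in CH2Cl2 should give 6,6'-dibromo-1H,1'H-3,3'-biindole F3. Treatment with Boc2O and catalytic DMAP in MeCN should give di-tert-butyl 6,6'-dibromo-1H,1'H-[3,3'-biindole]-1,1'-dicarboxylate F4. Deprotonation at C2 and C2' with LiN(iPr)2 in THF at −78 °C, which leaves aryl bromides alone, and quenching with 1,2-dibromotetrachloroethane should give di-tert-butyl 2,2',6,6'-tetrabromo-1H,1'H-[3,3'-biindole]-1,1'-dicarboxylate F5. Methanolysis of the two carbamates (K2CO3, MeOH/THF, rt) should release 6.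

3. Step 1. Copper may dimerise the alkyne oxidatively (Glaser coupling) or cyclise the product prematurely, and the discrimination between iodide and bromide may erode if the mixture has to be warmed. The fallback is a copper-free Negishi alkynylation; it sets out from 2 and 1 and comes back at 3. Deprotonation of 2 with n-BuLi in THF at −78 °C and transmetalation with ZnCl2 should give chloro[(triethylsilyl)ethynyl]zinc F6. Coupling of F6 with 1 under Pd(PPh3)4 in THF at rt should engage only the C–I bond and give 3.

**Further compounds**

F1 | step 2 | 6-bromo-1H-indole | Brc1ccc2cc[nH]c2c1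
F2 | step 2 | 6-bromo-3-(6-bromo-1H-indol-3-yl)-3-hydroxyindolin-2-one (racemic) | O=C1Nc2cc(Br)ccc2C1(O)c1c[nH]c2cc(Br)ccc12
F3 | step 2 | 6,6'-dibromo-1H,1'H-3,3'-biindole | Brc1ccc2c(-c3c[nH]c4cc(Br)ccc34)c[nH]c2c1
F4 | step 3 | di-tert-butyl 6,6'-dibromo-1H,1'H-[3,3'-biindole]-1,1'-dicarboxylate | CC(C)(C)OC(=O)n1cc(-c2cn(C(=O)OC(C)(C)C)c3cc(Br)ccc23)c2ccc(Br)cc21
F5 | step 3 | di-tert-butyl 2,2',6,6'-tetrabromo-1H,1'H-[3,3'-biindole]-1,1'-dicarboxylate | CC(C)(C)OC(=O)n1c(Br)c(-c2c(Br)n(C(=O)OC(C)(C)C)c3cc(Br)ccc23)c2ccc(Br)cc21
F6 | step 1 | chloro[(triethylsilyl)ethynyl]zinc | CC[Si](CC)(CC)C#C[Zn]Cl
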